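The 2-hydroxy-1,4-naphthoquinone core is the enol of naphthalene-1,2,4-trione, so the C1(=O)–C2(OH) pair of the quinone ring stands at the oxidation level of oxalic acid. The quinone ring is therefore closed by a [4+2] double acylation: a C,C-dinucleophile, carbanionic at the ring-fusion carbon C8a of the benzo ring and at the ketone α-carbon (the future C3), takes up both carbonyl carbons of diethyl oxalate, forming C8a–C1 and C3–C2 in one operation without any redox adjustment. The precursor is the enolate of a 2-bromophenyl ketone that already carries the 3-hydroxy-2,2-dimethylpropyl chain; the acid, made from (S)-linalool, is attached last by esterification.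

Key step: step 3

Assumption: (S)-(+)-linalool of high enantiomeric purity and methyl 4,4-dimethyl-5-oxopentanoate are taken as catalogue compounds; the target stereocentre is (S) and comes unchanged from (S)-linalool.

Step 1
Reactants: 1 methyl 4,4-dimethyl-5-oxopentanoate
Product: 3 5,5-dimethyltetrahydro-2H-pyran-2-one, via methyl 5-hydroxy-4,4-dimethylpentanoate 2 (not isolated)
Conditions: NaBH4, MeOH, 0 °C; then p-TsOH (cat.), toluene, 80 °C
Reagents that add atoms: none
Why: NaBH4 should reduce the aldehyde chemoselectively beside the methyl ester, and the δ-hydroxy ester should then lactonise under acid catalysis (intramolecular transesterification), helped by the gem-dimethyl group.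

Step 2
Reactants: 3 5,5-dimethyltetrahydro-2H-pyran-2-one; 4 1-bromo-2-iodobenzene
Product: 6 1-(2-bromophenyl)-5-hydroxy-4,4-dimethylpentan-1-one, via 2-bromophenylmagnesium chloride 5 (not isolated)
Conditions: 4, i-PrMgCl·LiCl (1.05 equiv), THF, −15 °C; then added to 3 (1.2 equiv), THF, −78 → −20 °C; aq. NH4Cl
Reagents that add atoms: none
Why: Iodine–magnesium exchange should occur only at the C–I bond, and Grignard addition to the δ-lactone should stop after one addition because the magnesium hemiketal alkoxide persists at low temperature and the ortho-bromine shields the ketone once it is released.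

Step 3
Reactants: 6 1-(2-bromophenyl)-5-hydroxy-4,4-dimethylpentan-1-one; 7 diethyl oxalate
Product: 10 2-hydroxy-3-(3-hydroxy-2,2-dimethylpropyl)naphthalene-1,4-dione, via lithiated enolate 8 (not isolated), via aryl glyoxylate enolate 9 (not isolated)
Conditions: KH (2.2 equiv), THF, 0 °C → rt; t-BuLi (2.1 equiv), −78 °C; 7 (1.05 equiv), −78 °C → rt; 1 M HCl
Reagents that add atoms: none
Why: KH should convert 6 into its alkoxide and (Z)-enolate (which also masks the ketone), bromine–lithium exchange with t-BuLi should then give the C,C-dinucleophile 8, whose aryllithium adds once to diethyl oxalate to give the aryl glyoxylate 9 (bond C8a–C1) and whose enolate carbon then attacks the remaining ester carbonyl with loss of ethoxide (bond C3–C2). The closest known reaction types are halogen–lithium exchange on a ketone masked as its enolate, acylation of an aryllithium by a dialkyl oxalate, the Claisen (Dieckmann-type) condensation, and the isatin synthesis from ortho-lithiated anilide dianions and diethyl oxalate. The six-membered quinone ring closes in the 6-(enolendo)-exo-trig mode by polar addition–elimination at the ester carbonyl. No stereocentre is formed. The step needs a single addition of the aryllithium to the oxalate, which the persistence of the tetrahedral adduct at −78 °C should secure, and C-acylation in preference to O-acylation or aldol attack on the new keto group, which should follow because only C-acylation leads irreversibly to the delocalised hydroxyquinone anion while the other closures are reversible. The site of annulation is fixed by the position of the bromine and by the only α-CH2 of the ketone, and the spectator alkoxide returns as the free primary alcohol on acidification.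

Step 4
Reactants: 11 (S)-(+)-linalool, (3S)-3,7-dimethylocta-1,6-dien-3-ol
Product: 12 (2E,6S)-6-hydroxy-2,6-dimethylocta-2,7-dienal
Conditions: SeO2 (1.2 equiv), 1,4-dioxane/H2O, 80 °C
Reagents that add atoms: selenium dioxide, O=[Se]=O
Why: Riley allylic oxidation (ene reaction, then [2,3]-sigmatropic shift) should attack the (E)-methyl group of the trisubstituted alkene and carry on to the (E)-enal, while the tertiary carbinol stereocentre of (S)-linalool is not touched.

Step 5
Reactants: 12 (2E,6S)-6-hydroxy-2,6-dimethylocta-2,7-dienal
Product: 13 (2E,6S)-6-hydroxy-2,6-dimethylocta-2,7-dienoic acid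
Conditions: NaClO2, NaH2PO4, 2-methyl-2-butene, t-BuOH/H2O, rt
Reagents that add atoms: sodium chlorite, [Na+].[O-]Cl=O
Why: Pinnick oxidation should convert the enal into the acid without touching the alkenes, the alkene geometry or the tertiary allylic alcohol, the scavenger removing the hypochlorous acid formed.

Step 6
Reactants: 10 2-hydroxy-3-(3-hydroxy-2,2-dimethylpropyl)naphthalene-1,4-dione; 13 (2E,6S)-6-hydroxy-2,6-dimethylocta-2,7-dienoic acid
Product: 15 3-(3-hydroxy-1,4-dioxo-1,4-dihydronaphthalen-2-yl)-2,2-dimethylpropyl (2E,6S)-6-hydroxy-2,6-dimethylocta-2,7-dienoate, via mixed anhydride 14 (not isolated)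
Conditions: 13 (1.2 equiv), 2,4,6-trichlorobenzoyl chloride (1.2 equiv), Et3N (2.5 equiv), THF, rt; then 10, DMAP (0.2 equiv), toluene, rt; MeOH/aq. NaHCO3, then citric acid work-up
Reagents that add atoms: none
Why: In this Yamaguchi esterification DMAP should open the mixed anhydride at the less hindered acyl group and the acylpyridinium should acylate the primary neopentyl hydroxyl, while the tertiary hydroxyl of 13 is too hindered and the quinone 2-OH, present as a poorly nucleophilic delocalised anion, gives at most a labile enol ester that is itself an acyl donor and is cleaved in the bicarbonate/methanol work-up; the stereocentre and the E-alkene are not involved.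

Compound list
1 | methyl 4,4-dimethyl-5-oxopentanoate | COC(=O)CCC(C)(C)C=O | starting material
2 | methyl 5-hydroxy-4,4-dimethylpentanoate | COC(=O)CCC(C)(C)CO | intermediate
3 | 5,5-dimethyltetrahydro-2H-pyran-2-one | O=C1CCC(C)(C)CO1 | intermediate
4 | 1-bromo-2-iodobenzene | Brc1ccccc1I | starting material
5 | 2-bromophenylmagnesium chloride | Brc1ccccc1[Mg]Cl | intermediate
6 | 1-(2-bromophenyl)-5-hydroxy-4,4-dimethylpentan-1-one | O=C(CCC(C)(C)CO)c1ccccc1Br | intermediate
7 | diethyl oxalate | CCOC(=O)C(=O)OCC | starting material
8 | lithiated enolate: dipotassium (Z)-1-(2-lithiophenyl)-4,4-dimethylpent-1-ene-1,5-diolate | [K+].[K+].[O-]CC(C)(C)C/C=C(\[O-])c1ccccc1[Li] | intermediate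
9 | aryl glyoxylate enolate: dipotassium (Z)-1-[2-(2-ethoxy-2-oxoacetyl)phenyl]-4,4-dimethylpent-1-ene-1,5-diolate | [K+].[K+].[O-]CC(C)(C)C/C=C(\[O-])c1ccccc1C(=O)C(=O)OCC | intermediate
10 | 2-hydroxy-3-(3-hydroxy-2,2-dimethylpropyl)naphthalene-1,4-dione | OCC(C)(C)CC1=C(O)C(=O)c2ccccc2C1=O | intermediate
11 | (S)-(+)-linalool, (3S)-3,7-dimethylocta-1,6-dien-3-ol | C=C[C@@](C)(O)CCC=C(C)C | starting material
12 | (2E,6S)-6-hydroxy-2,6-dimethylocta-2,7-dienal | C=C[C@@](C)(O)CC/C=C(\C)C=O | intermediate
13 | (2E,6S)-6-hydroxy-2,6-dimethylocta-2,7-dienoic acid | C=C[C@@](C)(O)CC/C=C(\C)C(=O)O | intermediate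
14 | mixed anhydride: (2E,6S)-6-hydroxy-2,6-dimethylocta-2,7-dienoic 2,4,6-trichlorobenzoic anhydride | C=C[C@@](C)(O)CC/C=C(\C)C(=O)OC(=O)c1c(Cl)cc(Cl)cc1Cl | intermediate
15 | 3-(3-hydroxy-1,4-dioxo-1,4-dihydronaphthalen-2-yl)-2,2-dimethylpropyl (2E,6S)-6-hydroxy-2,6-dimethylocta-2,7-dienoate | C=C[C@@](C)(O)CC/C=C(\C)C(=O)OCC(C)(C)CC1=C(O)C(=O)c2ccccc2C1=O | target

Total step count: 6. Longest linear sequence: 4 steps (steps 1, 2, 3 and 6); steps 4 and 5 form the second branch.

Steps most likely to fail

Step 3. The bromine–lithium exchange may stay incomplete in the mixed potassium/lithium aggregate, the aryllithium may be protonated before it is acylated, or the enolate may be acylated by the oxalate between molecules before the ring closes. The fallback sets out from 6 and comes back at 10, and it splits the annulation into two separately controlled operations with a latent enolate. Silylation of 6 with TMSOTf/Et3N in CH2Cl2 at 0 °C would give [(1Z)-1-(2-bromophenyl)-4,4-dimethyl-5-(trimethylsilyloxy)pent-1-en-1-yl]oxy(trimethyl)silane F1. Bromine–lithium exchange with t-BuLi in Et2O at −78 °C and addition to 7 would give, after neutral work-up, ethyl 2-{2-[(1Z)-4,4-dimethyl-1,5-bis(trimethylsilyloxy)pent-1-en-1-yl]phenyl}-2-oxoacetate F2. Fluoride (TBAF, THF, 0 °C) would then release the enolate for the Claisen ring closure and remove the second silyl group, and acidification would give 10.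

Step 6. Acylation may go to the acidic enol hydroxyl of the quinone, and the neopentyl alcohol may react slowly, so that mixed and doubly acylated material results. The fallback sets out from 10 and comes back at 15, masking the hydroxyquinone for the esterification. Methylation of 10 with trimethylsilyldiazomethane in toluene/MeOH would give 2-(3-hydroxy-2,2-dimethylpropyl)-3-methoxynaphthalene-1,4-dione F3; an O-methyl regioisomer would serve equally, since both hydrolyse to the same hydroxyquinone. Yamaguchi esterification with 13 would give 3-(3-methoxy-1,4-dioxo-1,4-dihydronaphthalen-2-yl)-2,2-dimethylpropyl (2E,6S)-6-hydroxy-2,6-dimethylocta-2,7-dienoate F4. Brief treatment with LiOH in THF/H2O at 0 °C would cleave the vinylogous methyl ester by addition–elimination, far faster than the hindered enoate, and give 15.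

Step 2. A second addition of the Grignard reagent to the ring-opened ketone may compete and give a tertiary carbinol. The fallback sets out from 3 and comes back at 6. Opening of 3 with N,O-dimethylhydroxylamine hydrochloride and i-PrMgCl in THF at −20 °C would give the Weinreb amide 5-hydroxy-N-methoxy-N,4,4-trimethylpentanamide F5. After deprotonation of its hydroxyl with one equivalent of i-PrMgCl, addition of 5 would stop at the chelated tetrahedral adduct and give 6 on work-up.

Further compounds
F1 | step 3 | [(1Z)-1-(2-bromophenyl)-4,4-dimethyl-5-(trimethylsilyloxy)pent-1-en-1-yl]oxy(trimethyl)silane | C[Si](C)(C)OCC(C)(C)C/C=C(\O[Si](C)(C)C)c1ccccc1Br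
F2 | step 3 | ethyl 2-{2-[(1Z)-4,4-dimethyl-1,5-bis(trimethylsilyloxy)pent-1-en-1-yl]phenyl}-2-oxoacetate | C[Si](C)(C)OCC(C)(C)C/C=C(\O[Si](C)(C)C)c1ccccc1C(=O)C(=O)OCC
F3 | step 6 | 2-(3-hydroxy-2,2-dimethylpropyl)-3-methoxynaphthalene-1,4-dione | COC1=C(CC(C)(C)CO)C(=O)c2ccccc2C1=O
F4 | step 6 | 3-(3-methoxy-1,4-dioxo-1,4-dihydronaphthalen-2-yl)-2,2-dimethylpropyl (2E,6S)-6-hydroxy-2,6-dimethylocta-2,7-dienoate | C=C[C@@](C)(O)CC/C=C(\C)C(=O)OCC(C)(C)CC1=C(OC)C(=O)c2ccccc2C1=O
F5 | step 2 | 5-hydroxy-N-methoxy-N,4,4-trimethylpentanamide | CON(C)C(=O)CCC(C)(C)CO
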